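**Plan**
- Retrosynthetic cuts, in order: the coumarate ester C–O bond; the aryl–CH2 bond of the hydroxypropyl chain at C5; the C3–C3a bond of the dihydrofuran ring; the C2–aryl bond.
- Enabling feature: C3 of the dihydrobenzofuran carries both the ring aryl carbon C3a and an exocyclic oxygenated one-carbon unit (the CH2O of the ester). That is the footprint of a 1,2-aryl shift, so this carbon is read as the former carbonyl C4 of a flavanone. The six-membered pyranone ring (O1, C2, C3, C4, C4a, C8a) contracts to the five-membered ring (O1, C2, C3, C3a, C7a).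
- Forward order: chromone, then (R)-flavanone by asymmetric conjugate arylation, then oxidative ring contraction to the trans-2-aryl-2,3-dihydrobenzofuran-3-carboxylate, then Negishi attachment of the C3 chain, LiAlH4 reduction, Mitsunobu esterification with p-coumaric acid and desilylation.
- Stereochemistry: C2 comes from the ligand-controlled conjugate addition; C3 is relayed from C2 in the ring contraction (trans). No later step touches either centre.
- Helpers: an aryl bromide holds the place of the side chain, and a pivalate on the B-ring phenol deactivates that ring during the key step. Both are converted or removed afterwards.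

Key step: step 5

Assumption: (S)-t-BuPyOx is taken to deliver the aryl group to the chromone face that gives the (2R)-flavanone, by analogy with its sense of induction on cyclic enones; if the sense is opposite, the (R)-ligand is used with no other change.

**Route**

Step 1
Reactants: 1 2'-hydroxy-3'-methoxyacetophenone
Product: 2 1-(5-bromo-2-hydroxy-3-methoxyphenyl)ethan-1-one
Conditions: NBS, MeCN, 0 °C → rt
Reagents that add atoms: N-bromosuccinimide, O=C1CCC(=O)N1Br
Why: Electrophilic aromatic bromination; the free phenol directs to its para position (C5), which is also meta to the acetyl group, and both ortho positions of the phenol are blocked.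

Step 2
Reactants: 2 1-(5-bromo-2-hydroxy-3-methoxyphenyl)ethan-1-one
Product: 4 6-bromo-8-methoxy-4H-chromen-4-one, via enaminone 3 (not isolated)
Conditions: DMF-DMA, PhMe, 100 °C; then conc. HCl, CH2Cl2, 40 °C
Reagents that add atoms: N,N-dimethylformamide dimethyl acetal, COC(OC)N(C)C
Why: Condensation of the methyl ketone with DMF-DMA to the enaminone, then acid-promoted intramolecular oxa-Michael addition and loss of dimethylamine, is the standard chromone synthesis from 2'-hydroxyacetophenones.

Step 3
Reactants: 5 (4-hydroxy-3-methoxyphenyl)boronic acid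
Product: 6 [3-methoxy-4-(pivaloyloxy)phenyl]boronic acid
Conditions: PivCl, pyridine, CH2Cl2, 0 °C → rt; then H2O/THF
Reagents that add atoms: pivaloyl chloride, CC(C)(C)C(=O)Cl
Why: O-acylation of the phenol; the aqueous stir hydrolyses any B–O acyl species and boroxine back to the boronic acid, and the pivalate serves as an acid-stable, electron-withdrawing mask for the phenol.

Step 4
Reactants: 4 6-bromo-8-methoxy-4H-chromen-4-one; 6 [3-methoxy-4-(pivaloyloxy)phenyl]boronic acid
Product: 7 4-[(2R)-6-bromo-8-methoxy-4-oxochroman-2-yl]-2-methoxyphenyl pivalate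
Conditions: Pd(OCOCF3)2 (5 mol%), (S)-t-BuPyOx (6 mol%), NH4PF6 (30 mol%), H2O (5 equiv), ClCH2CH2Cl, 60 °C
Reagents that add atoms: none
Why: Pd(II)-catalysed asymmetric conjugate addition of an arylboronic acid to a chromone (transmetalation, enantio-determining insertion of C2=C3 into the Ar–Pd bond in the chiral pyridine-oxazoline pocket, protonolysis of the Pd enolate) should set C2 as R; the non-basic medium avoids retro-oxa-Michael opening, and Pd(II) leaves the aryl bromide untouched.

Step 5
Reactants: 7 4-[(2R)-6-bromo-8-methoxy-4-oxochroman-2-yl]-2-methoxyphenyl pivalate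
Product: 11 methyl (2R,3R)-5-bromo-7-methoxy-2-[3-methoxy-4-(pivaloyloxy)phenyl]-2,3-dihydro-1-benzofuran-3-carboxylate, via methyl enol ether 8 (not isolated), via iodane ketal 9 (not isolated), via orthoester 10 (not isolated)
Conditions: PhI(OAc)2 (1.2 equiv), conc. H2SO4, HC(OMe)3, rt; then H2O, aq. NaHCO3
Reagents that add atoms: trimethyl orthoformate, COC(OC)OC; water (work-up), O
Why: Acid and orthoformate should convert the ketone into methyl enol ether 8, PhI(OAc)2 adds to C3 anti to the C2 aryl group and methanol caps C4 to give the trans-diequatorial iodane ketal 9, and the C4–C4a bond (antiperiplanar to the equatorial C3–I bond and pushed by two methoxy groups) then shifts from C4 to C3 as PhI leaves, giving a dimethoxycarbenium ion that is caught as orthoester 10 and hydrolysed to ester 11 on work-up. The closest known reaction type is the iodine(III)- or thallium(III)-mediated oxidative rearrangement of flavanones and chroman-4-ones to methyl 2-aryl-2,3-dihydrobenzofuran-3-carboxylates, a 1,2-aryl shift of a ketone ketal. The five-membered ring is closed not by a cyclisation but by ring contraction: a suprafacial 1,2-shift of aryl carbon C4a through a bridged phenonium ion forms C3–C3a and expels C4 as the exocyclic ester carbon. C2 is untouched; C3 is set trans to the C2 aryl group because the iodane enters anti to that group and is displaced with inversion, and since the ester α-CH is epimerisable, trans is also the thermodynamic outcome. The step needs ring contraction to beat the 2→3 shift of the B ring (isoflavone), solvolysis at C3 and arene oxidation; this is secured by the diequatorial geometry of 9 (C2 aryl gauche to C–I), by the pivalate that lowers the migratory aptitude and oxidisability of the B ring, and by carrying a bromide at C6 in place of the oxygenated side chain.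

Step 6
Reactants: 12 (3-bromopropoxy)(tert-butyl)dimethylsilane
Product: 13 {3-[(tert-butyldimethylsilyl)oxy]propyl}zinc bromide (LiCl complex, THF solution)
Conditions: Zn dust (activated with BrCH2CH2Br, TMSCl), LiCl, THF, 50 °C
Reagents that add atoms: zinc, [Zn]
Why: LiCl-assisted oxidative insertion of zinc into a primary alkyl bromide; the silyl ether is inert and the reagent is used as a titrated solution.

Step 7
Reactants: 11 methyl (2R,3R)-5-bromo-7-methoxy-2-[3-methoxy-4-(pivaloyloxy)phenyl]-2,3-dihydro-1-benzofuran-3-carboxylate; 13 {3-[(tert-butyldimethylsilyl)oxy]propyl}zinc bromide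
Product: 14 methyl (2R,3R)-5-{3-[(tert-butyldimethylsilyl)oxy]propyl}-7-methoxy-2-[3-methoxy-4-(pivaloyloxy)phenyl]-2,3-dihydro-1-benzofuran-3-carboxylate
Conditions: Pd(OAc)2 (2 mol%), SPhos (4 mol%), THF, rt
Reagents that add atoms: none
Why: Negishi sp3–sp2 cross-coupling of a primary alkylzinc halide with an aryl bromide; the neutral conditions tolerate both esters and avoid base-induced β-elimination of the phenoxide from the β-aryloxy ester, which would open the ring.

Step 8
Reactants: 14 methyl (2R,3R)-5-{3-[(tert-butyldimethylsilyl)oxy]propyl}-7-methoxy-2-[3-methoxy-4-(pivaloyloxy)phenyl]-2,3-dihydro-1-benzofuran-3-carboxylate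
Product: 15 4-[(2R,3S)-5-{3-[(tert-butyldimethylsilyl)oxy]propyl}-3-(hydroxymethyl)-7-methoxy-2,3-dihydro-1-benzofuran-2-yl]-2-methoxyphenol
Conditions: LiAlH4, THF, −20 → 0 °C; Rochelle salt work-up
Reagents that add atoms: none
Why: Hydride reduction of the methyl ester to the primary alcohol with concurrent reductive cleavage of the aryl pivalate; no bond at a stereocentre is broken (the C3 descriptor changes from R to S only through CIP priorities) and the alkyl silyl ether survives.

Step 9
Reactants: 15 4-[(2R,3S)-5-{3-[(tert-butyldimethylsilyl)oxy]propyl}-3-(hydroxymethyl)-7-methoxy-2,3-dihydro-1-benzofuran-2-yl]-2-methoxyphenol; 16 (E)-4-hydroxycinnamic acid (p-coumaric acid)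
Product: 17 [(2R,3S)-5-{3-[(tert-butyldimethylsilyl)oxy]propyl}-2-(4-hydroxy-3-methoxyphenyl)-7-methoxy-2,3-dihydro-1-benzofuran-3-yl]methyl (E)-3-(4-hydroxyphenyl)prop-2-enoate
Conditions: PPh3, DIAD, THF, 0 °C → rt
Reagents that add atoms: none
Why: Mitsunobu esterification, known to be chemoselective for unprotected phenolic acids and primary alcohols: only the carboxylic acid (pKa about 4.5) protonates the betaine, only the aliphatic alcohol forms an alkoxyphosphonium ion, and the two phenols (pKa about 10) remain spectators.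

Step 10
Reactants: 17 [(2R,3S)-5-{3-[(tert-butyldimethylsilyl)oxy]propyl}-2-(4-hydroxy-3-methoxyphenyl)-7-methoxy-2,3-dihydro-1-benzofuran-3-yl]methyl (E)-3-(4-hydroxyphenyl)prop-2-enoate
Product: 18 [(2R,3S)-2-(4-hydroxy-3-methoxyphenyl)-5-(3-hydroxypropyl)-7-methoxy-2,3-dihydro-1-benzofuran-3-yl]methyl (E)-3-(4-hydroxyphenyl)prop-2-enoate (CNP0202924.1)
Conditions: HF·pyridine, pyridine, THF, 0 °C → rt
Reagents that add atoms: none
Why: Fluoride-driven cleavage of the primary silyl ether under buffered conditions should leave the cinnamate ester, the E-alkene, the benzylic aryl ether and both phenols intact.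

**Compound list**

1 | 2'-hydroxy-3'-methoxyacetophenone | CC(=O)c1cccc(OC)c1O | starting material
2 | 1-(5-bromo-2-hydroxy-3-methoxyphenyl)ethan-1-one | CC(=O)c1cc(Br)cc(OC)c1O | intermediate
3 | (E)-1-(5-bromo-2-hydroxy-3-methoxyphenyl)-3-(dimethylamino)prop-2-en-1-one | CN(C)/C=C/C(=O)c1cc(Br)cc(OC)c1O | intermediate
4 | 6-bromo-8-methoxy-4H-chromen-4-one | O=c1ccoc2c(OC)cc(Br)cc12 | intermediate
5 | (4-hydroxy-3-methoxyphenyl)boronic acid | COc1cc(B(O)O)ccc1O | starting material
6 | [3-methoxy-4-(pivaloyloxy)phenyl]boronic acid | COc1cc(B(O)O)ccc1OC(=O)C(C)(C)C | intermediate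
7 | 4-[(2R)-6-bromo-8-methoxy-4-oxochroman-2-yl]-2-methoxyphenyl pivalate | O=C1C[C@H](c2ccc(OC(=O)C(C)(C)C)c(OC)c2)Oc2c(OC)cc(Br)cc21 | intermediate
8 | 4-[(2R)-6-bromo-4,8-dimethoxy-2H-chromen-2-yl]-2-methoxyphenyl pivalate | COC1=C[C@H](c2ccc(OC(=O)C(C)(C)C)c(OC)c2)Oc2c(OC)cc(Br)cc21 | intermediate
9 | 4-[(2S,3S)-3-[acetoxy(phenyl)-λ3-iodanyl]-6-bromo-4,4,8-trimethoxychroman-2-yl]-2-methoxyphenyl pivalate (aryl and iodanyl groups trans) | COC1(OC)[C@@H](I(OC(C)=O)c2ccccc2)[C@H](c2ccc(OC(=O)C(C)(C)C)c(OC)c2)Oc2c(OC)cc(Br)cc21 | intermediate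
10 | 4-[(2R,3R)-5-bromo-7-methoxy-3-(trimethoxymethyl)-2,3-dihydro-1-benzofuran-2-yl]-2-methoxyphenyl pivalate | COc1cc([C@@H]2Oc3c(OC)cc(Br)cc3[C@H]2C(OC)(OC)OC)ccc1OC(=O)C(C)(C)C | intermediate
11 | methyl (2R,3R)-5-bromo-7-methoxy-2-[3-methoxy-4-(pivaloyloxy)phenyl]-2,3-dihydro-1-benzofuran-3-carboxylate (2,3-trans) | COc1cc([C@@H]2Oc3c(OC)cc(Br)cc3[C@H]2C(=O)OC)ccc1OC(=O)C(C)(C)C | intermediate
12 | (3-bromopropoxy)(tert-butyl)dimethylsilane | CC(C)(C)[Si](C)(C)OCCCBr | starting material
13 | {3-[(tert-butyldimethylsilyl)oxy]propyl}zinc bromide | CC(C)(C)[Si](C)(C)OCCC[Zn]Br | intermediate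
14 | methyl (2R,3R)-5-{3-[(tert-butyldimethylsilyl)oxy]propyl}-7-methoxy-2-[3-methoxy-4-(pivaloyloxy)phenyl]-2,3-dihydro-1-benzofuran-3-carboxylate | COc1cc([C@@H]2Oc3c(OC)cc(CCCO[Si](C)(C)C(C)(C)C)cc3[C@H]2C(=O)OC)ccc1OC(=O)C(C)(C)C | intermediate
15 | 4-[(2R,3S)-5-{3-[(tert-butyldimethylsilyl)oxy]propyl}-3-(hydroxymethyl)-7-methoxy-2,3-dihydro-1-benzofuran-2-yl]-2-methoxyphenol | COc1cc([C@@H]2Oc3c(OC)cc(CCCO[Si](C)(C)C(C)(C)C)cc3[C@H]2CO)ccc1O | intermediate
16 | (E)-4-hydroxycinnamic acid (p-coumaric acid) | O=C(O)/C=C/c1ccc(O)cc1 | starting material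
17 | [(2R,3S)-5-{3-[(tert-butyldimethylsilyl)oxy]propyl}-2-(4-hydroxy-3-methoxyphenyl)-7-methoxy-2,3-dihydro-1-benzofuran-3-yl]methyl (E)-3-(4-hydroxyphenyl)prop-2-enoate | COc1cc([C@@H]2Oc3c(OC)cc(CCCO[Si](C)(C)C(C)(C)C)cc3[C@H]2COC(=O)/C=C/c2ccc(O)cc2)ccc1O | intermediate
18 | [(2R,3S)-2-(4-hydroxy-3-methoxyphenyl)-5-(3-hydroxypropyl)-7-methoxy-2,3-dihydro-1-benzofuran-3-yl]methyl (E)-3-(4-hydroxyphenyl)prop-2-enoate | COc1cc([C@@H]2Oc3c(OC)cc(CCCO)cc3[C@H]2COC(=O)/C=C/c2ccc(O)cc2)ccc1O | target

**Summary**

Total step count: 10.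
Longest linear sequence: 8 steps (1 → 2 → 4 → 7 → 11 → 14 → 15 → 17 → 18; steps 1, 2, 4, 5, 7, 8, 9 and 10).

Steps most likely to fail:

Step 5. The iodane ketal may follow other channels: migration of the C2 aryl group to C3 (towards an isoflavone), solvolytic capture at C3, or acid-induced ionisation at C2 with loss of enantiopurity. The fallback is a photochemical Wolff ring contraction; it sets out from 7 and comes back at 11. Kinetic enolisation of 7 (LiHMDS, THF, −78 °C) and acylation with 2,2,2-trifluoroethyl trifluoroacetate should give the 3-(trifluoroacetyl)flavanone F1. Detrifluoroacetylative diazo transfer (MsN3, Et3N, MeCN, H2O) should give the 3-diazoflavanone F2. Irradiation (λ > 300 nm) in methanol should expel nitrogen and shift the same aryl carbon from C4 to C3, now onto a carbene, to give the ketene F3. Methanol traps the ketene, with protonation anti to the aryl group expected to favour the cis ester F4, and equilibration at C3 (cat. DBU, CH2Cl2) should then give the trans ester 11.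

Step 4. Facial discrimination in the insertion step may be insufficient with the 8-methoxy chromone, or enantiopurity may erode through reversible ring opening to the 2'-hydroxychalcone. The fallback is a kinetic resolution; it sets out from 4 and 6 and comes back at 7. Conjugate addition with an achiral catalyst (Pd(OCOCF3)2, 2,2'-bipyridine, aqueous ClCH2CH2Cl, 60 °C) should give the racemic flavanone F5. Asymmetric transfer hydrogenation (RuCl(p-cymene)[(S,S)-TsDPEN], HCO2H/Et3N, EtOAc) is expected to reduce the (S)-ketone faster, with hydride delivered anti to the aryl group, to the cis-flavan-4-ol F6. F6 is separated by chromatography from unreacted (R)-ketone 7.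

Step 9. Chemoselectivity may be lost by O-alkylation of a phenol by the alkoxyphosphonium ion, or conversion of the β-branched alcohol may be poor. The fallback sets out from 15 and comes back at 17. Exhaustive carbodiimide acylation of both hydroxyl groups with commercial (E)-4-acetoxycinnamic acid (EDC·HCl, DMAP, CH2Cl2) should give the bis(4-acetoxycinnamate) F7. Pyrrolidine (THF, rt) should then cleave only the three phenolic esters (two aryl acetates and the aryl cinnamate) by aminolysis and leave the alkyl cinnamate, giving 17.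

Further compounds
F1 | step 5 | 4-[(2R)-6-bromo-8-methoxy-4-oxo-3-(trifluoroacetyl)chroman-2-yl]-2-methoxyphenyl pivalate (C3 epimers/enol form) | O=C1C(C(=O)C(F)(F)F)[C@H](c2ccc(OC(=O)C(C)(C)C)c(OC)c2)Oc2c(OC)cc(Br)cc21
F2 | step 5 | 4-[(2S)-6-bromo-3-diazo-8-methoxy-4-oxochroman-2-yl]-2-methoxyphenyl pivalate | O=C1C(=[N+]=[N-])[C@H](c2ccc(OC(=O)C(C)(C)C)c(OC)c2)Oc2c(OC)cc(Br)cc21
F3 | step 5 | 4-[5-bromo-7-methoxy-3-(oxomethylidene)-2,3-dihydro-1-benzofuran-2-yl]-2-methoxyphenyl pivalate (ketene; C2 configured as in 7) | O=C=C1[C@H](c2ccc(OC(=O)C(C)(C)C)c(OC)c2)Oc2c(OC)cc(Br)cc21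
F4 | step 5 | methyl (2R,3S)-5-bromo-7-methoxy-2-[3-methoxy-4-(pivaloyloxy)phenyl]-2,3-dihydro-1-benzofuran-3-carboxylate (2,3-cis) | COc1cc([C@@H]2Oc3c(OC)cc(Br)cc3[C@@H]2C(=O)OC)ccc1OC(=O)C(C)(C)C
F5 | step 4 | racemic 4-(6-bromo-8-methoxy-4-oxochroman-2-yl)-2-methoxyphenyl pivalate | O=C1CC(c2ccc(OC(=O)C(C)(C)C)c(OC)c2)Oc2c(OC)cc(Br)cc21
F6 | step 4 | 4-[(2S,4S)-6-bromo-4-hydroxy-8-methoxychroman-2-yl]-2-methoxyphenyl pivalate (2,4-cis) | O[C@H]1C[C@@H](c2ccc(OC(=O)C(C)(C)C)c(OC)c2)Oc2c(OC)cc(Br)cc21
F7 | step 9 | [(2R,3S)-2-{4-[(E)-3-(4-acetoxyphenyl)prop-2-enoyloxy]-3-methoxyphenyl}-5-{3-[(tert-butyldimethylsilyl)oxy]propyl}-7-methoxy-2,3-dihydro-1-benzofuran-3-yl]methyl (E)-3-(4-acetoxyphenyl)prop-2-enoate | COc1cc([C@@H]2Oc3c(OC)cc(CCCO[Si](C)(C)C(C)(C)C)cc3[C@H]2COC(=O)/C=C/c2ccc(OC(C)=O)cc2)ccc1OC(=O)/C=C/c1ccc(OC(C)=O)cc1
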